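# Farnesylemefuranone E: synthesis proposal

## The problem

Farnesylemefuranone E (10) is a phthalide (2-benzofuran-1(3H)-one: C1 carbonyl, O2, C3 methylene; ring A = benzene ring C3a–C7a, ring B = lactone) that carries on O5 the chain R = (2E,6E)-11-hydroxy-3,7,11-trimethyldodeca-2,6-dien-1-yl (primed numbers). Ring A is pentasubstituted: three neighbouring and different oxygens (C4–OH, C5–OR, C6–OMe), one hydrogen (C7), and ring B fused in one orientation only, with C3 on C3a beside the free hydroxyl and C1 on C7a beside C7–H. A synthesis must therefore tell the three oxygens apart, join R to the middle one through its primary allylic carbon C1′, and make the C3a–C3 bond at a ring carbon that is flanked on both sides. There is no stereocentre; the E olefins C2′=C3′ and C6′=C7′ come with a farnesyl precursor and only have to survive, and the C11′ tertiary alcohol is the Markovnikov hydrate of one of three trisubstituted olefins, which is a question of site selectivity. The allyl aryl ether will not survive Brønsted or Lewis acids, zerovalent palladium or strong heating; the tertiary alcohol eliminates or cyclizes onto the olefins under acid; the olefins exclude electrophilic halogen and peracids late in the route; the lactone excludes hydride and hydroxide; catechol-type intermediates oxidize in air under base. The feature that makes the key step possible is the row O4–C4 / C3a / C7a–C1: the C4 hydroxyl has C3a as its only free ortho position (C5 is substituted), so a phenoxide at O4 can deliver a one-carbon electrophile to C3a and nowhere else, and the oxygen of that new carbon then lies exactly one five-membered ring (ring B: C1, O2, C3, C3a, C7a) away from the carbon that C7a already carries.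

## Retrosynthesis

**10 to 7.** The C3a–C3 bond and the C1–O2 bond of ring B are cut, and C1 is returned from the acid to the aldehyde level. What remains is benzaldehyde 7, in which all three oxygens and the complete side chain are in place, and a one-carbon aldehyde reagent.
- Against the neighbouring cut at O5–C1′ (chain last), this leaves no regiochemical question on an advanced fragment.
- Against a cut at C7a–C1, it uses the only ring carbon that an oxygen substituent can activate: C7a is meta to O4 and O6 and has no directing neighbour.
- Against bringing C1 in as an ester, it needs no separate reduction, because the reagent that supplies C3 is also the oxidant for C1.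
- Precursor 7 lacks ring B, C3 and one oxidation level.
- The forward reaction must form a C–C bond at a flanked position ortho to the phenol, close ring B through lactol 9 (formed from the hydroxymethyl aldehyde 8), and oxidize C1. It must do so without touching the allyl aryl ether, the tertiary alcohol and the olefins.

**7 to 5 and 6.** The O5–C1′ bond is cut to give allylic bromide 5 and commercial 3,4-dihydroxy-5-methoxybenzaldehyde 6.
- Compound 6 already holds the methyl ether and both hydroxyls of ring A in the right order.
- Its two hydroxyls differ sharply: the one para to the formyl group is a vinylogous acid and is the one that must carry R.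
- The formyl group therefore serves twice, first as the element that selects the oxygen and then as the future C1.
- The forward reaction is an SN2 etherification at a primary allylic carbon, which must proceed without ionization so that C2′=C3′ stays E.

**5 to 4, 2 and 1.** The C1′–Br bond is traced back to the primary alcohol of diol 4. The C10′–H and C11′–O bonds are traced back, through epoxide 3 and bromohydrin 2, to the terminal olefin of commercial (2E,6E)-farnesyl acetate 1.
- Buying the C15 skeleton with both E olefins is simpler than any chain assembly.
- The only task is to hydrate one olefin of three, and a bromohydrin formed in aqueous medium is the precedented way to single out the terminal one.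
- The forward sequence must then remove the bromine reductively without touching the remaining olefins.

## Roads not taken

**Alternative 1: chain last (the most obvious route).**
- Cut: O5–C1′ as the final bond, giving 4,5-dihydroxy-6-methoxyphthalide A1 and bromide 5.
- Forward key step: base-mediated alkylation of A1 at O5, the hydroxyl para to the lactone carbonyl.
- Why the chosen plan is better: A1 has to be made first by the same C3a–C3 construction plus a separate reduction, so the route is one step longer. The O4/O5 decision falls on the union of the two most advanced fragments, where the acidifying group is only a lactone carbonyl; in 6 it is a formyl group, a stronger acceptor, and the phenol is commercial. Over-alkylation of A1 would consume 5, and A1 as a free catechol is prone to oxidation under the basic conditions.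

**Alternative 2: ring A built from a four-membered ring.**
- Cut: ring A across C4–C3a and C7–C7a, giving 4-chloro-2,3-dimethoxycyclobut-2-en-1-one A2 and 3-(tributylstannyl)furan-2(5H)-one A3.
- Forward key step: Stille coupling, thermal 4π ring opening to a dienylketene, and 6π closure with tautomerization to 4-hydroxy-5,6-dimethoxyphthalide A4.
- Why the chosen plan is better: the benzannulation would place all five substituents by connectivity, but O5 arrives as a methyl ether. A selective cleavage to A1 and the alkylation of Alternative 1 would still follow. The two alkoxy positions of the cyclobutenone cannot be told apart when it is made, so R cannot be carried through. A2 and A3 each need their own preparation, which gives away what the ring synthesis gains, since ring A with this oxygen pattern is commercial as 6.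

**Alternative 3: hydration last.**
- Cut: the C11′–O bond as the final bond, giving the farnesyl ether A6, made from A1 and commercial (2E,6E)-farnesyl bromide A5.
- Forward key step: a hydrogen-atom-transfer (Mukaiyama-type) Markovnikov hydration of A6 to 10.
- Why the chosen plan is better: this would save the chain steps, but C6′=C7′ and C10′=C11′ differ only by a remote methyl versus methylene group, and a hydrogen-atom-transfer catalyst has no structural handle on that difference. The regioisomeric alcohols would be very hard to separate, and the free phenol would sit under oxygen and a metal catalyst. The chosen route makes the same decision on 1, in an aqueous medium where chain folding provides the selectivity and the substrate class is precedented.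

Key step: step 5

Remark: 1 and 6 are taken as commercial; the C10′ stereocentre of 2 and 3 and the C1 stereocentre of 9 arise without control and disappear before 10.

## Route

Step 1
Reactants: 1 (2E,6E)-farnesyl acetate
Product: 2 (2E,6E)-10-bromo-11-hydroxy-3,7,11-trimethyldodeca-2,6-dien-1-yl acetate (racemic at C10)
Conditions: NBS, THF–H2O, 0 °C
Reagents that add atoms: N-bromosuccinimide, O=C1CCC(=O)N1Br; water, O
Why: Bromohydrin formation on polyprenyl acetates in aqueous THF is selective for the terminal C10′=C11′ olefin, the most exposed one when the chain folds in the polar medium and the one farthest from the deactivating allylic acetate; water opens the bromonium ion at the tertiary C11′ (Markovnikov), and the racemic C10′ centre is removed in step 2.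

Step 2
Reactants: 2 (2E,6E)-10-bromo-11-hydroxy-3,7,11-trimethyldodeca-2,6-dien-1-yl acetate
Product: 4 (2E,6E)-3,7,11-trimethyldodeca-2,6-diene-1,11-diol, via 10,11-epoxyfarnesol 3 (not isolated)
Conditions: LiAlH4, THF, 0 °C to 66 °C; then H2O, aq. NaOH
Reagents that add atoms: none
Why: LiAlH4 cleaves the acetate and deprotonates the tertiary alcohol; the bromohydrin alkoxide closes to epoxide 3 (intramolecular Williamson reaction), which hydride opens by SN2 attack at the less substituted C10′; direct hydride displacement of the bromide gives the same diol, so both pathways converge and the isolated olefins are untouched.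

Step 3
Reactants: 4 (2E,6E)-3,7,11-trimethyldodeca-2,6-diene-1,11-diol
Product: 5 (6E,10E)-12-bromo-2,6,10-trimethyldodeca-6,10-dien-2-ol
Conditions: CBr4, PPh3, CH2Cl2, −20 to 0 °C
Reagents that add atoms: carbon tetrabromide, BrC(Br)(Br)Br
Why: Appel reaction: the alkoxyphosphonium salt forms much faster at the unhindered primary allylic hydroxyl than at the tertiary one, and bromide displaces it by SN2 at C1′ at low temperature, which leaves the C2′=C3′ geometry intact; 5 is used directly.

Step 4
Reactants: 5 (6E,10E)-12-bromo-2,6,10-trimethyldodeca-6,10-dien-2-ol; 6 3,4-dihydroxy-5-methoxybenzaldehyde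
Product: 7 3-hydroxy-5-methoxy-4-(R-oxy)benzaldehyde, R = (2E,6E)-11-hydroxy-3,7,11-trimethyldodeca-2,6-dien-1-yl
Conditions: Li2CO3, DMF, 45 °C, under argon
Reagents that add atoms: none
Why: Williamson etherification under weak-base control: the hydroxyl of 6 that is para to the formyl group (the future O5) is the more acidic and is ionized selectively by Li2CO3, as in the known 4-O-selective alkylations of 3,4-dihydroxybenzaldehydes; SN2 attack on the primary allylic bromide keeps both E olefins.

Step 5
Reactants: 7 3-hydroxy-5-methoxy-4-(R-oxy)benzaldehyde
Product: 10 farnesylemefuranone E, via hydroxymethyl aldehyde 8 (not isolated), via lactol 9 (not isolated)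
Conditions: MgCl2, Et3N, (CH2O)n, MeCN, 80 °C; then cold 1 M HCl
Reagents that add atoms: formaldehyde (as paraformaldehyde), C=O
Why: Proposed new method: the closest known reaction type is the Casnati–Skattebøl ortho-formylation, in which a chloromagnesium phenoxide (ArOMgCl) delivers formaldehyde to its ortho carbon through a six-membered chelate and the resulting benzylic alkoxide is then oxidized by a second formaldehyde (Oppenauer-type hydride transfer); here the same first event places the C3 alkoxide of 8 on C3a, the only free position ortho to the O4 phenoxide (C5 is blocked, and C7, para to the phenoxide, lies outside the chelate). The alkoxide oxygen of 8 is four atoms from the formyl carbon on C7a and adds to it (5-exo-trig) to close ring B as the lactol alkoxide 9, the ring form that 2-(hydroxymethyl)benzaldehydes adopt. A hemiacetal alkoxide is a far better hydride donor than a simple benzylic alkoxide, so magnesium-bound formaldehyde is expected to take the hydride from C1 of 9 (Tishchenko-type step) and give the lactone irreversibly, with methanol as the only by-product. The orientation of the lactone is fixed by connectivity: C3 is the carbon that formaldehyde brings and C1 is the carbon that 7 already carries on C7a. Should the open form 8 be oxidized at C3 instead, the material is expected to funnel to the same product, because methoxide adds to the unchelated formyl group on C7a and its hemiacetal passes hydride to the chelated one on C3a (intramolecular Cannizzaro–Tishchenko reaction). No stereocentre remains, since the lactol carbon of 9 is oxidized, and the allyl aryl ether, tertiary alcohol and trisubstituted olefins are inert to this weakly basic medium, which contains no electrophilic oxidant.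

## Compound list

1 | (2E,6E)-farnesyl acetate, (2E,6E)-3,7,11-trimethyldodeca-2,6,10-trien-1-yl acetate | CC(=O)OC/C=C(\C)CC/C=C(\C)CCC=C(C)C | starting material
2 | (2E,6E)-10-bromo-11-hydroxy-3,7,11-trimethyldodeca-2,6-dien-1-yl acetate, racemic at C10 | CC(=O)OC/C=C(\C)CC/C=C(\C)CCC(Br)C(C)(C)O | intermediate
3 | 10,11-epoxyfarnesol, (2E,6E)-9-(3,3-dimethyloxiran-2-yl)-3,7-dimethylnona-2,6-dien-1-ol, racemic, formed and consumed in step 2 | OC/C=C(\C)CC/C=C(\C)CCC1OC1(C)C | intermediate
4 | (2E,6E)-3,7,11-trimethyldodeca-2,6-diene-1,11-diol | OC/C=C(\C)CC/C=C(\C)CCCC(C)(C)O | intermediate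
5 | (6E,10E)-12-bromo-2,6,10-trimethyldodeca-6,10-dien-2-ol | BrC/C=C(\C)CC/C=C(\C)CCCC(C)(C)O | intermediate
6 | 3,4-dihydroxy-5-methoxybenzaldehyde (5-hydroxyvanillin) | COc1cc(C=O)cc(O)c1O | starting material
7 | 3-hydroxy-4-{[(2E,6E)-11-hydroxy-3,7,11-trimethyldodeca-2,6-dien-1-yl]oxy}-5-methoxybenzaldehyde | COc1cc(C=O)cc(O)c1OC/C=C(\C)CC/C=C(\C)CCCC(C)(C)O | intermediate
8 | 3-hydroxy-2-(hydroxymethyl)-4-{[(2E,6E)-11-hydroxy-3,7,11-trimethyldodeca-2,6-dien-1-yl]oxy}-5-methoxybenzaldehyde, formed and consumed in step 5 | COc1cc(C=O)c(CO)c(O)c1OC/C=C(\C)CC/C=C(\C)CCCC(C)(C)O | intermediate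
9 | 5-{[(2E,6E)-11-hydroxy-3,7,11-trimethyldodeca-2,6-dien-1-yl]oxy}-6-methoxy-1,3-dihydro-2-benzofuran-1,4-diol, lactol, racemic at C1, formed and consumed in step 5 | COc1cc2c(c(O)c1OC/C=C(\C)CC/C=C(\C)CCCC(C)(C)O)COC2O | intermediate
10 | farnesylemefuranone E, 4-hydroxy-5-{[(2E,6E)-11-hydroxy-3,7,11-trimethyldodeca-2,6-dien-1-yl]oxy}-6-methoxy-2-benzofuran-1(3H)-one | COc1cc2c(c(O)c1OC/C=C(\C)CC/C=C(\C)CCCC(C)(C)O)COC2=O | target

## Step count and least certain steps

Total step count: 5. Longest linear sequence: 5 steps (1 → 2 → 4 → 5 → 7 → 10).

**Step 5 (key step, Proposed new method).**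
- What may go wrong: hydride transfer from formaldehyde-derived hemiacetal alkoxides to the formyl group of 7 before the C3a–C3 bond has formed (crossed Cannizzaro–Tishchenko reduction of the future C1). The cascade may also stop after oxidation of the open form 8 at C3 without the final intramolecular hydride shift. Attack at C3a, which is flanked by the formyl group and the phenoxide, may be slow.
- Fallback (known chemistry throughout): it sets out from bromide 5 and brings C1 in at the acid level, so that formaldehyde has only its established role. Methyl 3,4-dihydroxy-5-methoxybenzoate F1 is alkylated with 5 at the hydroxyl para to the ester (Li2CO3, DMF) to give methyl 3-hydroxy-5-methoxy-4-(R-oxy)benzoate F2. Casnati–Skattebøl formylation (MgCl2, Et3N, paraformaldehyde) then gives methyl 2-formyl-3-hydroxy-5-methoxy-4-(R-oxy)benzoate F3. NaBH4 (MeOH, 0 °C) reduces the formyl group, and methyl 3-hydroxy-2-(hydroxymethyl)-5-methoxy-4-(R-oxy)benzoate F4 lactonizes in the flask to 10, where the fallback rejoins the route.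

**Step 4.**
- What may go wrong: competing alkylation at the second hydroxyl or at both; ionization of the allylic bromide with allylic transposition or loss of E geometry; air oxidation of the catechol anion.
- Fallback: it sets out from bromide 5 and removes the regiochemical question by using a phenol with one hydroxyl only. 4-Hydroxy-3-iodo-5-methoxybenzaldehyde F5 is alkylated with 5 (K2CO3, DMF) to 3-iodo-5-methoxy-4-(R-oxy)benzaldehyde F6. Miyaura borylation (B2pin2, Pd(dppf)Cl2, KOAc, dioxane, 80 °C) gives 3-methoxy-4-(R-oxy)-5-(4,4,5,5-tetramethyl-1,3,2-dioxaborolan-2-yl)benzaldehyde F7. Oxidation of the C–B bond (NaBO3·4H2O, THF–H2O) returns the route at 7.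

**Step 3.**
- What may go wrong: substitution or elimination at the tertiary C11′ hydroxyl; allylic transposition; decomposition of the labile bromide before it is used.
- Fallback: it sets out from diol 4 and avoids a discrete allylic halide. Mitsunobu etherification of 4 with 6 (PPh3, DIAD, THF, 0 °C) activates only the primary allylic hydroxyl as its alkoxyphosphonium salt and ionizes only the more acidic phenol. It comes back to the route at 7. No new compound arises (F0).

**Step 2.**
- What may go wrong: incomplete removal of bromine; Lewis-acid-assisted opening of epoxide 3 at the tertiary carbon with hydride delivery to C11′ (regioisomeric secondary alcohol); elimination to an allylic alcohol.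
- Fallback: it sets out from bromohydrin 2 and removes the bromine by a radical chain instead of an ionic path. Bu3SnH with AIBN (benzene, 80 °C) gives (2E,6E)-11-hydroxy-3,7,11-trimethyldodeca-2,6-dien-1-yl acetate F8. Methanolysis of the acetate (K2CO3, MeOH) returns the route at 4.

## Further compounds

F1 | step 5 | methyl 3,4-dihydroxy-5-methoxybenzoate | COC(=O)c1cc(O)c(O)c(OC)c1
F2 | step 5 | methyl 3-hydroxy-4-{[(2E,6E)-11-hydroxy-3,7,11-trimethyldodeca-2,6-dien-1-yl]oxy}-5-methoxybenzoate | COC(=O)c1cc(O)c(OC/C=C(\C)CC/C=C(\C)CCCC(C)(C)O)c(OC)c1
F3 | step 5 | methyl 2-formyl-3-hydroxy-4-{[(2E,6E)-11-hydroxy-3,7,11-trimethyldodeca-2,6-dien-1-yl]oxy}-5-methoxybenzoate | COC(=O)c1cc(OC)c(OC/C=C(\C)CC/C=C(\C)CCCC(C)(C)O)c(O)c1C=O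
F4 | step 5 | methyl 3-hydroxy-2-(hydroxymethyl)-4-{[(2E,6E)-11-hydroxy-3,7,11-trimethyldodeca-2,6-dien-1-yl]oxy}-5-methoxybenzoate | COC(=O)c1cc(OC)c(OC/C=C(\C)CC/C=C(\C)CCCC(C)(C)O)c(O)c1CO
F5 | step 4 | 4-hydroxy-3-iodo-5-methoxybenzaldehyde (5-iodovanillin) | COc1cc(C=O)cc(I)c1O
F6 | step 4 | 3-iodo-5-methoxy-4-{[(2E,6E)-11-hydroxy-3,7,11-trimethyldodeca-2,6-dien-1-yl]oxy}benzaldehyde | COc1cc(C=O)cc(I)c1OC/C=C(\C)CC/C=C(\C)CCCC(C)(C)O
F7 | step 4 | 3-methoxy-4-{[(2E,6E)-11-hydroxy-3,7,11-trimethyldodeca-2,6-dien-1-yl]oxy}-5-(4,4,5,5-tetramethyl-1,3,2-dioxaborolan-2-yl)benzaldehyde | COc1cc(C=O)cc(B2OC(C)(C)C(C)(C)O2)c1OC/C=C(\C)CC/C=C(\C)CCCC(C)(C)O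
F0 | step 3 | none | none
F8 | step 2 | (2E,6E)-11-hydroxy-3,7,11-trimethyldodeca-2,6-dien-1-yl acetate | CC(=O)OC/C=C(\C)CC/C=C(\C)CCCC(C)(C)O
A1 | alternative 1 | 4,5-dihydroxy-6-methoxy-2-benzofuran-1(3H)-one (4,5-dihydroxy-6-methoxyphthalide) | COc1cc2c(c(O)c1O)COC2=O
A2 | alternative 2 | 4-chloro-2,3-dimethoxycyclobut-2-en-1-one | COC1=C(OC)C(Cl)C1=O
A3 | alternative 2 | 3-(tributylstannyl)furan-2(5H)-one | CCCC[Sn](CCCC)(CCCC)C1=CCOC1=O
A4 | alternative 2 | 4-hydroxy-5,6-dimethoxy-2-benzofuran-1(3H)-one | COc1cc2c(c(O)c1OC)COC2=O
A5 | alternative 3 | (2E,6E)-farnesyl bromide, (2E,6E)-1-bromo-3,7,11-trimethyldodeca-2,6,10-triene | BrC/C=C(\C)CC/C=C(\C)CCC=C(C)C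
A6 | alternative 3 | 4-hydroxy-6-methoxy-5-{[(2E,6E)-3,7,11-trimethyldodeca-2,6,10-trien-1-yl]oxy}-2-benzofuran-1(3H)-one | COc1cc2c(c(O)c1OC/C=C(\C)CC/C=C(\C)CCC=C(C)C)COC2=O
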